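**Retrosynthetic overview**

1. Ring A is numbered with the diaryl-ether carbon as carbon 1, the hydroxyl carbons as carbons 2 and 4, and the pentyl carbon as carbon 6. It is a 4-aryloxyphenol: the ether oxygen on carbon 1 stands para to the hydroxyl on carbon 4. This is the pattern left when a heteroatom-bearing carbene carbon and a chromium-bound CO end up 1,4 in a newly built benzene ring.
2. Ring A is therefore cut into an aryloxy(1-tert-butoxyvinyl)carbene complex of Cr(CO)5 (carbons 1, 2 and 3), one CO ligand (carbon 4) and 1-(trimethylsilyl)hept-1-yne (carbons 5 and 6). The ring bonds between carbons 1 and 6, carbons 4 and 5, and carbons 3 and 4 form in one benzannulation, with silicon steering pentyl to carbon 6.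
3. The carbene complex comes from lithiated tert-butyl vinyl ether and Cr(CO)6 through the acyl chromate, O-acetylation and exchange of acetate for the ring B phenol. Ring B is numbered from its hydroxyl carbon: hydroxyl at position 1, CO2Me at position 2, pentanoyl at position 3, OMe at position 5.
4. That phenol is made from 3,5-dimethoxybenzonitrile by butyl Grignard addition, ring bromination, ketalisation, Br–Li exchange with methoxycarbonylation, and ester-directed demethylation with BCl3.
5. Ring order: ring B is aromatic from the start, ring A is the only ring formed (step 9), and trifluoroacetic acid then removes the tert-butyl and silyl groups.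

Key step: step 9

Remark: the target has no stereocentre and no stereogenic double bond, so no stereocontrol is needed. In the SMILES of chromium complexes the Cr–CO and Cr=C bonds are drawn as double bonds, and the η6-arene complex 21 is written as two components.

**Route**

Step 1
Reactants: 1 3,5-dimethoxybenzonitrile
Product: 3 1-(3,5-dimethoxyphenyl)pentan-1-one, via bromomagnesium ketiminate 2 (not isolated)
Conditions: n-BuMgBr (1.5 equiv), THF, 0 °C → reflux; then 2 M aq HCl, rt
Reagents that add atoms: butylmagnesium bromide CCCC[Mg]Br; water O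
Why: Grignard addition to the nitrile stops at the N-magnesio ketimine, which cannot take up a second equivalent and is hydrolysed by aqueous acid to the aryl butyl ketone.

Step 2
Reactants: 3 1-(3,5-dimethoxyphenyl)pentan-1-one
Product: 4 1-(2-bromo-3,5-dimethoxyphenyl)pentan-1-one
Conditions: NBS (1.05 equiv), MeCN, 0 °C → rt
Reagents that add atoms: N-bromosuccinimide O=C1CCC(=O)N1Br
Why: Electrophilic aromatic bromination should go to ring position 2, para to one methoxy group and ortho to the other, because the equally activated position 4 is screened by two flanking methoxy groups, as is usual for 3,5-dimethoxyphenyl carbonyl compounds.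

Step 3
Reactants: 4 1-(2-bromo-3,5-dimethoxyphenyl)pentan-1-one
Product: 5 2-(2-bromo-3,5-dimethoxyphenyl)-2-butyl-1,3-dioxolane
Conditions: HOCH2CH2OH (5 equiv), p-TsOH·H2O (5 mol%), toluene, reflux, Dean–Stark trap
Reagents that add atoms: ethane-1,2-diol OCCO
Why: Acid-catalysed ketalisation with azeotropic removal of water masks the ketone so that it survives the aryllithium of the next step.

Step 4
Reactants: 5 2-(2-bromo-3,5-dimethoxyphenyl)-2-butyl-1,3-dioxolane
Product: 8 methyl 2,4-dimethoxy-6-pentanoylbenzoate, via aryllithium 6 (not isolated), via ketal ester 7 (not isolated)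
Conditions: n-BuLi (1.05 equiv), THF, −78 °C; cannulation into ClCO2Me (3 equiv), THF, −78 °C → rt; then 2 M aq HCl, THF, 40 °C
Reagents that add atoms: methyl chloroformate COC(=O)Cl; water O
Why: Bromine–lithium exchange and C-acylation by the chloroformate put the ester on the carbon that carried bromine (the 2,6-disubstituted benzoate is too hindered to take up a second aryllithium), and acid hydrolysis of the dioxolane then returns the ketone.

Step 5
Reactants: 8 methyl 2,4-dimethoxy-6-pentanoylbenzoate
Product: 10 methyl 2-hydroxy-4-methoxy-6-pentanoylbenzoate, via aryl dichloroborinate 9 (not isolated)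
Conditions: BCl3 (1 M in CH2Cl2, 2.2 equiv), CH2Cl2, −78 → 0 °C; then ice-water
Reagents that add atoms: none
Why: In this chelation-controlled Lewis-acid ether cleavage, BCl3 bound to the ester carbonyl removes only the ortho methyl group through a six-membered chelate, the 4-methoxy group and the methyl ester stay, and water hydrolyses the B–O bond.

Step 6
Reactants: 11 hept-1-yne
Product: 13 trimethyl(hept-1-yn-1-yl)silane, via heptynyllithium 12 (not isolated)
Conditions: n-BuLi (1.05 equiv), THF, −78 °C; Me3SiCl, −78 °C → rt
Reagents that add atoms: chlorotrimethylsilane C[Si](C)(C)Cl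
Why: Deprotonation of the terminal alkyne and C-silylation of the lithium acetylide is a routine way to cap the alkyne with the group that will direct the benzannulation.

Step 7
Reactants: 14 tert-butyl vinyl ether; 15 chromium hexacarbonyl Cr(CO)6
Product: 18 tetramethylammonium pentacarbonyl[2-(tert-butoxy)prop-2-enoyl]chromate, via alkoxyvinyllithium 16 (not isolated), via lithium acyl chromate 17 (not isolated)
Conditions: 14 (1.5 equiv), t-BuLi (1.0 equiv), THF, −78 → 0 °C; addition to Cr(CO)6, THF, −78 °C → rt; Me4NBr, degassed H2O, extraction into CH2Cl2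
Reagents that add atoms: tetramethylammonium bromide C[N+](C)(C)C.[Br-]
Why: Alpha-lithiation of the alkyl vinyl ether (oxygen acidifies the adjacent vinyl C–H) and Fischer-type addition of the vinyllithium to a CO ligand give the acyl chromate, which is taken on as its storable tetramethylammonium salt.

Step 8
Reactants: 18 tetramethylammonium pentacarbonyl[2-(tert-butoxy)prop-2-enoyl]chromate; 10 methyl 2-hydroxy-4-methoxy-6-pentanoylbenzoate
Product: 20 pentacarbonyl{[5-methoxy-2-(methoxycarbonyl)-3-pentanoylphenoxy][1-(tert-butoxy)ethenyl]methylidene}chromium, via acetoxycarbene complex 19 (not isolated)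
Conditions: AcBr (1.05 equiv), CH2Cl2, −40 °C, 45 min; then 10, i-Pr2NEt (1.1 equiv), CH2Cl2, −40 → 0 °C; cold filtration through silica under argon, used at once
Reagents that add atoms: none
Why: O-Acylation of the acyl chromate gives a carbene complex with an anhydride-like leaving group, and addition–elimination of the phenol at the carbene carbon (the acyloxy-to-aryloxy exchange that is the standard entry to aryloxy Fischer carbene complexes) installs the ring B aryloxy group without strong base.

Step 9
Reactants: 20 pentacarbonyl{[5-methoxy-2-(methoxycarbonyl)-3-pentanoylphenoxy][1-(tert-butoxy)ethenyl]methylidene}chromium; 13 trimethyl(hept-1-yn-1-yl)silane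
Product: 22 methyl 2-[2-tert-butoxy-4-hydroxy-6-pentyl-5-(trimethylsilyl)phenoxy]-4-methoxy-6-pentanoylbenzoate, via tricarbonylchromium arene complex 21 (not isolated)
Conditions: 13 (2 equiv), THF (0.05 M), 55 °C, argon, 12–24 h; then air, Et2O, rt, daylight
Reagents that add atoms: none
Why: Thermal loss of one CO from 20 lets the alkyne bind and insert into the Cr=C bond so that the carbene carbon (carbon 1 of ring A) bonds to the pentyl-bearing alkyne carbon (carbon 6); the silyl-bearing carbon becomes the new carbene carbon, takes up a CO ligand (the bond between carbons 4 and 5) and gives a chromium-bound dienylketene, which closes and tautomerises to the phenol. The closest known reaction type is the Dötz benzannulation of aryloxy(alkenyl)carbene chromium complexes with alkynes to 4-aryloxyphenols, together with that of alpha-alkoxyalkenyl complexes made from lithiated enol ethers. Ring A is closed by 6π-electrocyclisation of the dienylketene (the bond between carbons 3 and 4, from the CH2 terminus of the alkoxyvinyl group to the ketene carbon), the last bond of a formal [3+2+1] assembly. No stereocentre is formed. The step needs a single alkyne orientation, and the trimethylsilyl group should secure it: as the larger substituent it sits on the alkyne carbon that stays on chromium and meets CO, so silicon ends at carbon 5 next to the new hydroxyl and pentyl at carbon 6 next to the ether carbon. Because no base is present and the temperature stays near 55 °C, the enolisable keto ester of ring B cannot undergo Claisen-type closure to an indane-1,3-dione, and exposure to air then frees 22 from the Cr(CO)3 fragment of 21.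

Step 10
Reactants: 22 methyl 2-[2-tert-butoxy-4-hydroxy-6-pentyl-5-(trimethylsilyl)phenoxy]-4-methoxy-6-pentanoylbenzoate
Product: 23 methyl 2-(2,4-dihydroxy-6-pentylphenoxy)-4-methoxy-6-pentanoylbenzoate (target)
Conditions: CF3CO2H/CH2Cl2 (1:4), 1,3-dimethoxybenzene (10 equiv), 0 °C → rt; evaporation
Reagents that add atoms: none
Why: Acidolysis cleaves the aryl tert-butyl ether (the cation is taken up by the scavenger arene in a Friedel–Crafts alkylation) and ipso-protonation of the silyl-bearing carbon, activated by the ortho hydroxyl and the para oxygen, brings about protodesilylation, so one acid treatment should unveil both the hydroxyl on carbon 2 and the hydrogen on carbon 5 of ring A.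

**Compound list**

1 | 3,5-dimethoxybenzonitrile | COc1cc(OC)cc(C#N)c1 | starting material
2 | bromomagnesium salt of 1-(3,5-dimethoxyphenyl)pentan-1-imine | CCCCC(=N[Mg]Br)c1cc(OC)cc(OC)c1 | intermediate
3 | 1-(3,5-dimethoxyphenyl)pentan-1-one | CCCCC(=O)c1cc(OC)cc(OC)c1 | intermediate
4 | 1-(2-bromo-3,5-dimethoxyphenyl)pentan-1-one | CCCCC(=O)c1cc(OC)cc(OC)c1Br | intermediate
5 | 2-(2-bromo-3,5-dimethoxyphenyl)-2-butyl-1,3-dioxolane | CCCCC1(OCCO1)c1cc(OC)cc(OC)c1Br | intermediate
6 | [2-(2-butyl-1,3-dioxolan-2-yl)-4,6-dimethoxyphenyl]lithium | [Li]c1c(OC)cc(OC)cc1C1(CCCC)OCCO1 | intermediate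
7 | methyl 2-(2-butyl-1,3-dioxolan-2-yl)-4,6-dimethoxybenzoate | COC(=O)c1c(OC)cc(OC)cc1C1(CCCC)OCCO1 | intermediate
8 | methyl 2,4-dimethoxy-6-pentanoylbenzoate | CCCCC(=O)c1cc(OC)cc(OC)c1C(=O)OC | intermediate
9 | methyl 2-[(dichloroboranyl)oxy]-4-methoxy-6-pentanoylbenzoate | CCCCC(=O)c1cc(OC)cc(OB(Cl)Cl)c1C(=O)OC | intermediate
10 | methyl 2-hydroxy-4-methoxy-6-pentanoylbenzoate | CCCCC(=O)c1cc(OC)cc(O)c1C(=O)OC | intermediate
11 | hept-1-yne | CCCCCC#C | starting material
12 | hept-1-yn-1-yllithium | [Li]C#CCCCCC | intermediate
13 | trimethyl(hept-1-yn-1-yl)silane | CCCCCC#C[Si](C)(C)C | intermediate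
14 | tert-butyl vinyl ether | C=COC(C)(C)C | starting material
15 | chromium hexacarbonyl, Cr(CO)6 | O=C=[Cr](=C=O)(=C=O)(=C=O)(=C=O)=C=O | starting material
16 | [1-(tert-butoxy)ethenyl]lithium | [Li]C(=C)OC(C)(C)C | intermediate
17 | lithium pentacarbonyl[2-(tert-butoxy)prop-2-enoyl]chromate | [Li+].[O-]C(C(=C)OC(C)(C)C)=[Cr](=C=O)(=C=O)(=C=O)(=C=O)=C=O | intermediate
18 | tetramethylammonium pentacarbonyl[2-(tert-butoxy)prop-2-enoyl]chromate | C[N+](C)(C)C.[O-]C(C(=C)OC(C)(C)C)=[Cr](=C=O)(=C=O)(=C=O)(=C=O)=C=O | intermediate
19 | pentacarbonyl{(acetyloxy)[1-(tert-butoxy)ethenyl]methylidene}chromium | CC(=O)OC(C(=C)OC(C)(C)C)=[Cr](=C=O)(=C=O)(=C=O)(=C=O)=C=O | intermediate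
20 | pentacarbonyl{[5-methoxy-2-(methoxycarbonyl)-3-pentanoylphenoxy][1-(tert-butoxy)ethenyl]methylidene}chromium | O=C=[Cr](=C=O)(=C=O)(=C=O)(=C=O)=C(Oc1cc(OC)cc(C(=O)CCCC)c1C(=O)OC)C(=C)OC(C)(C)C | intermediate
21 | tricarbonylchromium complex of 22, η6-bound to ring A | CCCCCc1c([Si](C)(C)C)c(O)cc(OC(C)(C)C)c1Oc1cc(OC)cc(C(=O)CCCC)c1C(=O)OC.O=C=[Cr](=C=O)=C=O | intermediate
22 | methyl 2-[2-tert-butoxy-4-hydroxy-6-pentyl-5-(trimethylsilyl)phenoxy]-4-methoxy-6-pentanoylbenzoate | CCCCCc1c([Si](C)(C)C)c(O)cc(OC(C)(C)C)c1Oc1cc(OC)cc(C(=O)CCCC)c1C(=O)OC | intermediate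
23 | methyl 2-(2,4-dihydroxy-6-pentylphenoxy)-4-methoxy-6-pentanoylbenzoate | CCCCCc1cc(O)cc(O)c1Oc1cc(OC)cc(C(=O)CCCC)c1C(=O)OC | target

**Step count**

Total steps: 10. Longest linear sequence: 8 steps (steps 1–5, 8, 9, 10, from 3,5-dimethoxybenzonitrile).

**Steps most likely to fail**

1. Step 9 (key step). The hindered internal silyl alkyne may insert more slowly than the labile aryloxycarbene complex decays. Insertion may also leak to the other alkyne orientation, or the sequence may stop at a silyl-stabilised dienylketene whose geometry does not allow ring closure. A shift of silicon from carbon 5 of ring A to the oxygen on carbon 4 would do no harm, since step 10 removes the silyl group from either place. The fallback keeps the carbene logic but fixes the regiochemistry in a (Z)-dienyl group and needs no alkyne: it is the photochemical ortho-benzannulation of a dienylcarbene complex, in which CO inserts at the carbene carbon and becomes the hydroxyl carbon at position 2 of ring A. It sets out from phenol 10 and Cr(CO)6 15 (with commercial non-3-yn-2-one) and comes back to the route at target 23. Non-3-yn-2-one is hydroiodinated (NaI, AcOH, rt) to (3Z)-4-iodonon-3-en-2-one F1. Silylation (i-Pr3SiOTf, Et3N, CH2Cl2, 0 °C) gives {[(3Z)-4-iodonona-1,3-dien-2-yl]oxy}tri(propan-2-yl)silane F2; the bulky silyl group is chosen so that it does not migrate to the vinyl anion. Iodine–lithium exchange (t-BuLi, Et2O, −78 °C), addition to 15 and cation exchange with Me4NBr give tetramethylammonium pentacarbonyl{(2Z)-2-pentyl-4-[tri(propan-2-yl)silyloxy]penta-2,4-dienoyl}chromate F3. Acetyl bromide and then phenol 10, as in step 8, give pentacarbonyl{[5-methoxy-2-(methoxycarbonyl)-3-pentanoylphenoxy][(3Z)-2-{[tri(propan-2-yl)silyl]oxy}nona-1,3-dien-4-yl]methylidene}chromium F4. Irradiation with visible light (λ > 420 nm, so that the aryl ketone of ring B is not excited) under CO (1 atm) in THF should bring about CO insertion and 6π closure to methyl 2-(2-hydroxy-6-pentyl-4-{[tri(propan-2-yl)silyl]oxy}phenoxy)-4-methoxy-6-pentanoylbenzoate F5. Bu4NF buffered with AcOH in THF at 0 °C then gives 23.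

2. Step 8. The phenol is hydrogen-bonded to its ortho ester and electron-poor, so it may displace acetate more slowly than the acetoxycarbene complex 19 decomposes above about −20 °C, or it may be acetylated at oxygen instead. The fallback gives up chromium for the diaryl ether bond and uses a copper-catalysed Ullmann-type coupling. It sets out from phenol 10 (with commercial olivetol, 5-pentylbenzene-1,3-diol) and comes back to the route at target 23. The ketone of 10 is first masked (ethane-1,2-dithiol, BF3·OEt2, CH2Cl2) as methyl 2-(2-butyl-1,3-dithiolan-2-yl)-6-hydroxy-4-methoxybenzoate F6, so that the base of the coupling cannot close the keto ester to an indane-1,3-dione. Olivetol is benzylated (BnBr, K2CO3, DMF) to 1,3-bis(benzyloxy)-5-pentylbenzene F7. Iodination (N-iodosuccinimide, cat. CF3CO2H, MeCN, 0 °C) goes para to one benzyloxy group and between the other and the pentyl group, giving 1,5-bis(benzyloxy)-2-iodo-3-pentylbenzene F8. CuI (20 mol%), picolinic acid (40 mol%) and K3PO4 in DMSO at 90 °C couple F6 and F8 to methyl 2-[2,4-bis(benzyloxy)-6-pentylphenoxy]-6-(2-butyl-1,3-dithiolan-2-yl)-4-methoxybenzoate F9. MeI and CaCO3 in aqueous MeCN free the ketone to give methyl 2-[2,4-bis(benzyloxy)-6-pentylphenoxy]-4-methoxy-6-pentanoylbenzoate F10. Hydrogenolysis (H2, Pd/C, EtOAc) removes both benzyl groups and gives 23.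

3. Step 4. The aryllithium 6, flanked by a methoxy group and the ketal-bearing carbon, may be protonated before it is acylated or may be acylated only in part, and the ketal next to the new ester may hydrolyse sluggishly. The fallback avoids both the organolithium and the ketal: palladium-catalysed methoxycarbonylation of the aryl bromide. It sets out from bromo ketone 4 and comes back to the route at keto ester 8, so that steps 3 and 4 are skipped. Compound 4 is heated with Pd(OAc)2 (5 mol%), Xantphos (10 mol%), CO (1 atm), excess MeOH and Et3N in toluene at 90 °C; the excess methanol should intercept the acylpalladium intermediate before the neighbouring ketone can trap it through its enol oxygen, and the weak amine base should not enolise the product towards Claisen-type closure.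

**Further compounds**

F1 | step 9 | (3Z)-4-iodonon-3-en-2-one | CCCCC/C(I)=C/C(C)=O
F2 | step 9 | {[(3Z)-4-iodonona-1,3-dien-2-yl]oxy}tri(propan-2-yl)silane | CCCCC/C(I)=C/C(=C)O[Si](C(C)C)(C(C)C)C(C)C
F3 | step 9 | tetramethylammonium pentacarbonyl{(2Z)-2-pentyl-4-[tri(propan-2-yl)silyloxy]penta-2,4-dienoyl}chromate | C[N+](C)(C)C.[O-]C(/C(CCCCC)=C\C(=C)O[Si](C(C)C)(C(C)C)C(C)C)=[Cr](=C=O)(=C=O)(=C=O)(=C=O)=C=O
F4 | step 9 | pentacarbonyl{[5-methoxy-2-(methoxycarbonyl)-3-pentanoylphenoxy][(3Z)-2-{[tri(propan-2-yl)silyl]oxy}nona-1,3-dien-4-yl]methylidene}chromium | O=C=[Cr](=C=O)(=C=O)(=C=O)(=C=O)=C(Oc1cc(OC)cc(C(=O)CCCC)c1C(=O)OC)/C(CCCCC)=C\C(=C)O[Si](C(C)C)(C(C)C)C(C)C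
F5 | step 9 | methyl 2-(2-hydroxy-6-pentyl-4-{[tri(propan-2-yl)silyl]oxy}phenoxy)-4-methoxy-6-pentanoylbenzoate | CCCCCc1cc(O[Si](C(C)C)(C(C)C)C(C)C)cc(O)c1Oc1cc(OC)cc(C(=O)CCCC)c1C(=O)OC
F6 | step 8 | methyl 2-(2-butyl-1,3-dithiolan-2-yl)-6-hydroxy-4-methoxybenzoate | COC(=O)c1c(O)cc(OC)cc1C1(CCCC)SCCS1
F7 | step 8 | 1,3-bis(benzyloxy)-5-pentylbenzene | CCCCCc1cc(OCc2ccccc2)cc(OCc2ccccc2)c1
F8 | step 8 | 1,5-bis(benzyloxy)-2-iodo-3-pentylbenzene | CCCCCc1cc(OCc2ccccc2)cc(OCc2ccccc2)c1I
F9 | step 8 | methyl 2-[2,4-bis(benzyloxy)-6-pentylphenoxy]-6-(2-butyl-1,3-dithiolan-2-yl)-4-methoxybenzoate | CCCCCc1cc(OCc2ccccc2)cc(OCc2ccccc2)c1Oc1cc(OC)cc(C2(CCCC)SCCS2)c1C(=O)OC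
F10 | step 8 | methyl 2-[2,4-bis(benzyloxy)-6-pentylphenoxy]-4-methoxy-6-pentanoylbenzoate | CCCCCc1cc(OCc2ccccc2)cc(OCc2ccccc2)c1Oc1cc(OC)cc(C(=O)CCCC)c1C(=O)OC
F0 | step 4 | none | none
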